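**Plan**
Retrosynthesis: the primary alcohols at C9 and C9' and the ring A catechol are traced back to two alkyl esters and two aryl pivalates. Then C8–O4' and C7–C8 are cut at the same time.
Enabling feature: the three non-hydrogen neighbours of C8 are the ether oxygen O4' on ring B, the benzylic carbinol carbon C7 on ring A and the hydroxymethyl carbon C9. This is the pattern left when an (alkoxycarbonyl)carbene takes up an O–H nucleophile and then a C=O electrophile.
Forward: no ring is made. Rings A and B are bought as 3,4-dihydroxybenzaldehyde and hydroferulic acid and each is adjusted in one step. The chain is joined in one flask, ring B–O4'–C8 first and C8–C7–ring A second, and one hydride step finishes the molecule.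
Stereochemistry: C7 and C8 both arise in the union. A zirconium binaphtholate on the aldehyde picks the face at C7, its anti-selective open transition state sets C8 (erythro), and the reduction leaves both centres alone.

Key step: step 3

Assumption: the sense of induction of the zirconium binaphtholate has not been mapped for this substrate class, so the ligand enantiomer that opens the Re face of the aldehyde is chosen by trial and configurational correlation; both enantiomers are equally available.

Step 1
Reactants: 1 3-(4-hydroxy-3-methoxyphenyl)propanoic acid (hydroferulic acid)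
Product: 2 methyl 3-(4-hydroxy-3-methoxyphenyl)propanoate
Conditions: MeOH, H2SO4 (cat.), reflux
Reagents that add atoms: methanol, CO
Why: Fischer esterification of an unhindered aliphatic acid in excess methanol is driven by mass action and leaves the phenol and the aryl methyl ether untouched; the ester masks the future C9' alcohol, which would otherwise compete as an O–H donor in step 3, and no stereocentre is involved.

Step 2
Reactants: 3 3,4-dihydroxybenzaldehyde
Product: 4 3,4-bis(pivaloyloxy)benzaldehyde (4-formyl-1,2-phenylene bis(2,2-dimethylpropanoate))
Conditions: PivCl (2.4 equiv), Et3N (2.6 equiv), DMAP (cat.), CH2Cl2, 0 °C to rt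
Reagents that add atoms: pivaloyl chloride, CC(C)(C)C(=O)Cl
Why: DMAP-catalysed O-acylation (nucleophilic acyl-transfer catalysis) of both phenols by an acid chloride is routine for catechols, leaves the aldehyde alone and turns the donor catechol into an acceptor-substituted ring; no stereocentre is involved.

Step 3
Reactants: 2 methyl 3-(4-hydroxy-3-methoxyphenyl)propanoate; 4 3,4-bis(pivaloyloxy)benzaldehyde; 5 ethyl diazoacetate
Product: 8 ethyl (2S,3S)-3-[3,4-bis(pivaloyloxy)phenyl]-3-hydroxy-2-[2-methoxy-4-(3-methoxy-3-oxopropyl)phenoxy]propanoate (erythro; C2 = C8 and C3 = C7 of the target), via rhodium carbenoid 6 (not isolated), via oxonium ylide 7 (not isolated)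
Conditions: Rh2(OAc)4 (2 mol %), Zr(OtBu)4 (15 mol %), 3,3'-diiodo-BINOL (18 mol %, whichever enantiomer delivers (2S,3S)-8; catalyst preformed, tBuOH removed in vacuo), 4 Å MS, CH2Cl2, 0 °C; 4 (1.5 equiv); 5 (1.3 equiv) by syringe pump over 6 h
Reagents that add atoms: none
Why: Proposed new method: Rh2(OAc)4 expels N2 from 5 to give the electrophilic carbenoid 6, the phenolic oxygen O4' of 2 adds to the carbene carbon (the future C8) to give the protic oxonium ylide 7, and 7, reacting as an ester enol, attacks C7 of the zirconium-bound aldehyde 4 faster than its own proton transfer would turn it into the simple aryloxyacetate. The closest known reaction type is the dirhodium and Lewis acid co-catalysed three-component aldol-type trapping of alcohol-derived oxonium ylides of aryl diazoacetates by aldehydes; a phenol combined with an acceptor-only diazoacetate has not been shown there, although both are known partners in O–H insertion through the same kind of ylide. No ring is closed, since C8–O4' and C7–C8 are both formed in an open chain. C7 (S) is controlled by the chosen 3,3'-diiodobinaphtholate enantiomer on zirconium, which should leave the Re face of the coordinated aldehyde open, and C8 (S in the ester) is controlled by the open antiperiplanar transition state that makes such zirconium binaphtholates anti-selective irrespective of enol geometry, so that the Si face of the enol carbon bonds and the erythro isomer results. The step needs chemoselectivity for trapping over proton transfer and for rhodium over zirconium in the consumption of 5 (diazo aldol addition or homologation of 4 to a β-keto ester being the alternatives), and this is secured by the two electron-withdrawing acyloxy groups that make 4 a strongly activated acceptor, by the excess of 4 and by slow addition that keeps 5 at trace concentration. Pivalates are chosen over acetates because their hindered carbonyl groups resist acyl transfer to 2 or to zirconium alkoxides, and tBuOH is stripped from the catalyst so that 2 is the only free O–H donor.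

Step 4
Reactants: 8 ethyl (2S,3S)-3-[3,4-bis(pivaloyloxy)phenyl]-3-hydroxy-2-[2-methoxy-4-(3-methoxy-3-oxopropyl)phenoxy]propanoate
Product: 9 (1S,2R)-1-(3,4-dihydroxyphenyl)-2-[4-(3-hydroxypropyl)-2-methoxyphenoxy]propane-1,3-diol (target; 7S,8R, erythro)
Conditions: LiAlH4 (6 equiv), THF, 0 °C to rt, Ar, 8 added to the hydride; then degassed aq. HCl (1 M) to pH 3, 0 °C, EtOAc extraction under Ar
Reagents that add atoms: none
Why: Exhaustive LiAlH4 ester reduction, as practised on 2-aryloxy-3-hydroxy esters in the preparation of arylglycerol β-aryl ethers, converts the ethyl and methyl esters into the C9 and C9' primary alcohols and cleaves both aryl pivalates to the phenols, addition of 8 to excess hydride lets reduction outrun retro-aldol cleavage of the C7 alkoxide, and C7 and C8 are spectators (C8 changes descriptor from S to R only because CH2OH ranks below C7).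

**Compound list**
1 | 3-(4-hydroxy-3-methoxyphenyl)propanoic acid (hydroferulic acid) | COc1cc(CCC(=O)O)ccc1O | starting material
2 | methyl 3-(4-hydroxy-3-methoxyphenyl)propanoate | COc1cc(CCC(=O)OC)ccc1O | intermediate
3 | 3,4-dihydroxybenzaldehyde | O=Cc1ccc(O)c(O)c1 | starting material
4 | 3,4-bis(pivaloyloxy)benzaldehyde | O=Cc1ccc(OC(=O)C(C)(C)C)c(OC(=O)C(C)(C)C)c1 | intermediate
5 | ethyl diazoacetate | CCOC(=O)C=[N+]=[N-] | starting material
6 | rhodium carbenoid, Rh2(OAc)4=CHCO2Et | CCOC(=O)[CH]=[Rh+2].[Rh+2].CC(=O)[O-].CC(=O)[O-].CC(=O)[O-].CC(=O)[O-] | intermediate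
7 | protic oxonium ylide from 2 and the (ethoxycarbonyl)carbene unit | COc1cc(CCC(=O)OC)ccc1[OH+][CH-]C(=O)OCC | intermediate
8 | ethyl (2S,3S)-3-[3,4-bis(pivaloyloxy)phenyl]-3-hydroxy-2-[2-methoxy-4-(3-methoxy-3-oxopropyl)phenoxy]propanoate | COc1cc(CCC(=O)OC)ccc1O[C@H](C(=O)OCC)[C@@H](O)c1ccc(OC(=O)C(C)(C)C)c(OC(=O)C(C)(C)C)c1 | intermediate
9 | (1S,2R)-1-(3,4-dihydroxyphenyl)-2-[4-(3-hydroxypropyl)-2-methoxyphenoxy]propane-1,3-diol | COc1cc(CCCO)ccc1O[C@H](CO)[C@@H](O)c1ccc(O)c(O)c1 | target

Total step count: 4. Longest linear sequence: 3 (step 1 or step 2, then steps 3 and 4).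

**Steps most likely to fail**

Step 3. Three processes threaten it.
- Proton transfer within the phenol-derived ylide may outrun C–C bond formation.
- Zirconium may consume the diazo ester by direct addition to the aldehyde.
- The guaiacol unit may compete with the binaphtholate for zirconium and so erode facial and anti selectivity.

The fallback uses known chemistry, sets out from 2 and 4 and comes back at 9. Phenol 2 is O-alkylated with commercial (S)-4-benzyl-3-(chloroacetyl)oxazolidin-2-one (K2CO3, NaI cat., acetone; Williamson ether synthesis) to give the N-(aryloxyacetyl)oxazolidinone F1. Soft enolisation with Bu2BOTf and iPr2NEt touches only the imide and not the side-chain methyl ester. The Evans syn aldol addition to 4 should then give the (2S,3R) threo adduct F2, in which the auxiliary fixes C8. Mitsunobu inversion at the benzylic C7 (PPh3, DIAD, 4-nitrobenzoic acid, THF) should give the erythro (2S,3S) 4-nitrobenzoate F3. This aldol-then-inversion sequence is established for arylglycerol β-aryl ethers. LiBH4 in THF/MeOH removes the auxiliary reductively, reduces the methyl ester and cleaves the nitrobenzoate and both pivalates, which leads to 9.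

Step 4. The liberated catechol may oxidise in air during the aqueous work-up. The very polar pentaol may also be lost to the aluminium-containing aqueous phase or on silica. The fallback sets out from 8 and comes back at 9. The crude extract of the same reduction is not purified. It is silylated at once (TESCl, imidazole, DMF) to the pentakis(triethylsilyl) ether F4, a non-polar and air-stable derivative that can be chromatographed and stored. Et3N·3HF in THF then releases 9 with only volatile by-products, so the free catechol never meets silica, base or metal salts. A silyl derivative is preferred to a peracetate because a benzylic acetate para to a freed phenoxide would ionise to a quinone methide and scramble C7.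

Step 2. The second acylation takes place next to a bulky ester and may stall, and an aryl ester may be partly lost on aqueous work-up or silica. The fallback sets out from 3 and comes back at 9. Aldehyde 3 is treated with ethyl chloroformate and Et3N (CH2Cl2, 0 °C) to give 3,4-bis(ethoxycarbonyloxy)benzaldehyde F5. Its slim carbonate groups go on without crowding, withdraw electrons to a comparable degree and are less prone to acyl transfer than acetates. F5 takes the place of 4 under the conditions of step 3 and should give the erythro bis(carbonate) ester F6. The LiAlH4 conditions of step 4 reduce the carbonates along with the two esters, which leads to 9.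

**Further compounds**
F1 | step 3 | methyl 3-(4-{2-[(4S)-4-benzyl-2-oxooxazolidin-3-yl]-2-oxoethoxy}-3-methoxyphenyl)propanoate | COc1cc(CCC(=O)OC)ccc1OCC(=O)N1[C@@H](Cc2ccccc2)COC1=O
F2 | step 3 | (4S)-4-benzyl-3-{(2S,3R)-3-[3,4-bis(pivaloyloxy)phenyl]-3-hydroxy-2-[2-methoxy-4-(3-methoxy-3-oxopropyl)phenoxy]propanoyl}oxazolidin-2-one (threo) | COc1cc(CCC(=O)OC)ccc1O[C@H](C(=O)N1[C@@H](Cc2ccccc2)COC1=O)[C@H](O)c1ccc(OC(=O)C(C)(C)C)c(OC(=O)C(C)(C)C)c1
F3 | step 3 | (1S,2S)-3-[(4S)-4-benzyl-2-oxooxazolidin-3-yl]-1-[3,4-bis(pivaloyloxy)phenyl]-2-[2-methoxy-4-(3-methoxy-3-oxopropyl)phenoxy]-3-oxopropyl 4-nitrobenzoate (erythro) | COc1cc(CCC(=O)OC)ccc1O[C@H](C(=O)N1[C@@H](Cc2ccccc2)COC1=O)[C@@H](OC(=O)c1ccc(cc1)[N+](=O)[O-])c1ccc(OC(=O)C(C)(C)C)c(OC(=O)C(C)(C)C)c1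
F4 | step 4 | pentakis(triethylsilyl) ether of 9 (7S,8R) | COc1cc(CCCO[Si](CC)(CC)CC)ccc1O[C@H](CO[Si](CC)(CC)CC)[C@@H](O[Si](CC)(CC)CC)c1ccc(O[Si](CC)(CC)CC)c(O[Si](CC)(CC)CC)c1
F5 | step 2 | 3,4-bis(ethoxycarbonyloxy)benzaldehyde | O=Cc1ccc(OC(=O)OCC)c(OC(=O)OCC)c1
F6 | step 2 | ethyl (2S,3S)-3-[3,4-bis(ethoxycarbonyloxy)phenyl]-3-hydroxy-2-[2-methoxy-4-(3-methoxy-3-oxopropyl)phenoxy]propanoate | COc1cc(CCC(=O)OC)ccc1O[C@H](C(=O)OCC)[C@@H](O)c1ccc(OC(=O)OCC)c(OC(=O)OCC)c1
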